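**Retrosynthetic overview**
- The target comes last from exo-face cis-hydrogenation of the tetrasubstituted C=C shared by the carbocycle and a 2H-pyran (ring A). That alkene precursor has only the quinolinone-B-bearing CH, and the bridge it enforces, as stereocentres.
- The alkene precursor comes from a Lewis-acid intramolecular hetero-Diels–Alder/dehydration of a 3-acyl-4-hydroxyquinolinone onto an isobutenyl group, which closes the cyclohexene and pyran ring A together. Its ketone comes from a vinylogous Mukaiyama alkylation at a ketal carbon, which closes pyran ring B and makes the O–C(Me) quaternary carbon.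
- Key disconnection: the C3(quinolinone B)–CH bond, made with reversed polarity from the iodonium ylide of the quinoline-2,4-dione (an enolonium equivalent) and the chiral enamine of a ketal-masked levulinaldehyde. A Wittig reaction then turns the aldehyde carbon into the isobutenyl group.
- Ring order: both quinolinones are bought; stereogenic C–C bond, then pyran B, then cyclohexene plus pyran A in one operation, then saturation of the ring fusion.

Assumption: the configuration to be made is exactly that of the given SMILES (O, aryl, CMe2 and aryl all on one face of the cyclohexane), and every numbered starting material is bought as a catalogue chemical.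

**Step 1**
Reactants: 1 4-hydroxy-1-methylquinolin-2(1H)-one; 2 3-(2-methyl-1,3-dioxolan-2-yl)propanal
Product: 4 (3S)-2-hydroxy-5-methyl-3-[(2-methyl-1,3-dioxolan-2-yl)methyl]-2,3-dihydrofuro[3,2-c]quinolin-4(5H)-one (lactol form of the S-configured 2-quinolinonyl aldehyde; anomer mixture), via iodonium ylide 3 (not isolated)
Conditions: PhI(OAc)2 (1.0 equiv), CH2Cl2, 0 °C, 30 min; then 2 (2 equiv), (R)-2-[diphenyl(trimethylsilyloxy)methyl]pyrrolidine (20 mol %), −20 °C, 24 h
Reagents that add atoms: (diacetoxyiodo)benzene, CC(=O)OI(OC(C)=O)c1ccccc1 (its PhI unit sits only in intermediate 3 and leaves as iodobenzene)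
Why: Proposed new method: the acetic acid released protonates ylide 3 to a β-oxo-alkenyl(phenyl)-λ3-iodane, an enolonium equivalent of the quinolinedione, and the E-enamine of 2 attacks its C3 (ligand coupling at trivalent iodine, PhI as leaving group) on the face away from the CPh2OTMS group, so two carbons that are both nucleophilic in normal polarity are joined and the S aldehyde is trapped as lactol 4, which shields it from racemisation; closest known reaction types are the coupling of enolonium species with silyl enol ethers, the amine/copper-catalysed α-arylation and α-vinylation of aldehydes with iodonium salts, and the Jørgensen quinone α-arylation of aldehydes.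

**Step 2**
Reactants: 4 (3S)-lactol
Product: 5 4-hydroxy-1-methyl-3-[(2R)-4-methyl-1-(2-methyl-1,3-dioxolan-2-yl)pent-3-en-2-yl]quinolin-2(1H)-one
Conditions: i-PrPPh3 I (2.5 equiv), KN(SiMe3)2 (2.4 equiv), THF, 0 °C; then 4, −78 → 0 °C; aq. NH4Cl
Reagents that add atoms: isopropyltriphenylphosphonium iodide, CC(C)[P+](c1ccccc1)(c1ccccc1)c1ccccc1.[I-]
Why: Wittig olefination of the base-opened lactol with the non-stabilised isopropylidene ylide turns the aldehyde carbon into the nucleophilic CH=CMe2 group; the ketal is inert, and the quinolinolate anion formed first disfavours deprotonation at the stereocentre, whose descriptor changes from S to R only because the CIP priorities change.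

**Step 3**
Reactants: 5 (R)-isobutenyl ketal; 6 3-acetyl-4-hydroxy-1-methylquinolin-2(1H)-one
Product: 8 (4R)-2-[2-(4-hydroxy-1-methyl-2-oxo-1,2-dihydroquinolin-3-yl)-2-oxoethyl]-2,6-dimethyl-4-(2-methylprop-1-en-1-yl)-3,4-dihydro-2H-pyrano[3,2-c]quinolin-5(6H)-one (both C2 epimers), via bis-silyl dienol ether 7 (not isolated)
Conditions: 6 (1.5 equiv), TMSOTf, Et3N, CH2Cl2, 0 °C; then 5, TMSOTf (20 mol %), −78 → −20 °C; aq. NaHCO3
Reagents that add atoms: trimethylsilyl triflate, C[Si](C)(C)OS(=O)(=O)C(F)(F)F (silyl groups sit only in intermediate 7 and are lost on work-up)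
Why: TMSOTf opens the dioxolane, the neighbouring quinolinone oxygen closes pyran ring B to a cyclic tertiary oxocarbenium ion, and the terminal CH2 of the Chan-type dienol ether 7 adds to it (vinylogous Mukaiyama alkylation of a ketal under Noyori conditions); the new quaternary centre is not controlled here and both epimers are carried on.

**Step 4**
Reactants: 8 keto-pyran (C2 epimers)
Product: 10 didehydro-11: the bridged skeleton of the target with a C=C between the CMe2-bearing carbon and the quinolinone-A-bearing carbon (ring A is a 2,2-dimethyl-2H-pyran; R at the quinolinone-B-bearing CH), via tertiary carbinol cycloadduct 9 (not isolated)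
Conditions: Sc(OTf)3 (10 mol %), 4 Å MS, ClCH2CH2Cl, 60 °C
Reagents that add atoms: none
Why: The Sc(OTf)3-chelated 3-acyl-4-hydroxyquinolinone (exo-enol, a cationic 1-oxadiene) adds to the isobutenyl group in an intramolecular hetero-Diels–Alder (Prins-type carbonyl–olefin) reaction that only the 2,4-cis epimer can reach, the trans epimer re-entering by reversible oxa-Michael ring opening, and carbinol 9 dehydrates to the conjugated tetrasubstituted 2H-pyran (the analogue of the thermodynamically preferred Δ6a,10a-tetrahydrocannabinol); the bridge fixes the O–C(Me) centre cis to the aryl-bearing CH.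

**Step 5**
Reactants: 10 didehydro-11
Product: 11 target CNP0229685.5
Conditions: H2 (20 bar), Pd/C, EtOAc/AcOH, 50 °C
Reagents that add atoms: none
Why: Heterogeneous syn-hydrogenation of the chromene-type alkene; its endo face lies directly under the quinolinone B ring (the O–C=C bridge of the bicyclo[3.3.1] core), so both hydrogens arrive from the exo face and the two new stereocentres carry CMe2–O and quinolinone A on the bridge side, giving the cis-fused, all-cis target, as in the hydrogenation of Δ6a,10a-tetrahydrocannabinol to cis-hexahydrocannabinol.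

**Compound list**
1 | 4-hydroxy-1-methylquinolin-2(1H)-one | Cn1c(=O)cc(O)c2ccccc21 | starting material
2 | 3-(2-methyl-1,3-dioxolan-2-yl)propanal | CC1(CCC=O)OCCO1 | starting material
3 | 1-methyl-3-(phenyl-λ3-iodanylidene)quinoline-2,4(1H,3H)-dione (iodonium ylide, zwitterion) | Cn1c(=O)c([I+]c2ccccc2)c([O-])c2ccccc21 | intermediate
4 | (3S)-2-hydroxy-5-methyl-3-[(2-methyl-1,3-dioxolan-2-yl)methyl]-2,3-dihydrofuro[3,2-c]quinolin-4(5H)-one (lactol of (S)-2-(4-hydroxy-1-methyl-2-oxoquinolin-3-yl)-3-(2-methyl-1,3-dioxolan-2-yl)propanal, anomer mixture) | CC1(C[C@@H]2C(O)Oc3c2c(=O)n(C)c2ccccc32)OCCO1 | intermediate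
5 | 4-hydroxy-1-methyl-3-[(2R)-4-methyl-1-(2-methyl-1,3-dioxolan-2-yl)pent-3-en-2-yl]quinolin-2(1H)-one | CC1(C[C@H](C=C(C)C)c2c(O)c3ccccc3n(C)c2=O)OCCO1 | intermediate
6 | 3-acetyl-4-hydroxy-1-methylquinolin-2(1H)-one | CC(=O)c1c(O)c2ccccc2n(C)c1=O | starting material
7 | 1-methyl-4-(trimethylsilyloxy)-3-[1-(trimethylsilyloxy)ethenyl]quinolin-2(1H)-one | C=C(O[Si](C)(C)C)c1c(O[Si](C)(C)C)c2ccccc2n(C)c1=O | intermediate
8 | (4R)-2-[2-(4-hydroxy-1-methyl-2-oxo-1,2-dihydroquinolin-3-yl)-2-oxoethyl]-2,6-dimethyl-4-(2-methylprop-1-en-1-yl)-3,4-dihydro-2H-pyrano[3,2-c]quinolin-5(6H)-one (C2 epimer mixture, C2 left open in the SMILES) | O=C(CC1(C)C[C@H](C=C(C)C)c2c(O1)c1ccccc1n(C)c2=O)c1c(O)c2ccccc2n(C)c1=O | intermediate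
9 | hydrate of 10: tertiary alcohol at the quinolinone-A-bearing ring carbon of the bridged bis-pyran (the two ring-A fusion carbons left open) | Cn1c(=O)c2c(c3ccccc31)OC(C)(C)C1C2(O)C[C@]2(C)C[C@H]1c1c(c3ccccc3n(C)c1=O)O2 | intermediate
10 | didehydro-11: bridged bis(6-methylpyrano[3,2-c]quinolin-5-one) with a tetrasubstituted C=C at the ring A/carbocycle fusion; R at the quinolinone-B-bearing CH; O–C(Me) bridged cis to it | Cn1c(=O)c2c(c3ccccc31)OC(C)(C)C1=C2C[C@]2(C)C[C@H]1c1c(c3ccccc3n(C)c1=O)O2 | intermediate
11 | target CNP0229685.5: 2,2-dimethyl-dihydropyran ring A cis-fused to a cyclohexane that is bridged 1,3 by pyran ring B; O, quinolinone B, CMe2 and quinolinone A all on one face of the cyclohexane, C-methyl and the three CH hydrogens on the other | Cn1c(=O)c2c(c3ccccc31)OC(C)(C)[C@H]1[C@@H]2C[C@]2(C)C[C@H]1c1c(c3ccccc3n(C)c1=O)O2 | target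

**Totals and risks**
Total step count: 5. Longest linear sequence: 5 steps (1 → 4 → 5 → 8 → 10 → 11).

The three steps most likely to fail are steps 1, 4 and 5.

Step 1: the enamine may not capture the ylide without a metal, and lactol 4 could dehydrate to the aromatic furan (losing the stereocentre) or lose ee. The fallback sets out from 1: MesI(OAc)2 and TfOH give the isolable salt (4-hydroxy-1-methyl-2-oxo-1,2-dihydroquinolin-3-yl)(2,4,6-trimethylphenyl)iodonium triflate F1. This is coupled with 2 under dual catalysis by CuBr (10 mol %) and (2R,5R)-5-benzyl-2-tert-butyl-3-methylimidazolidin-4-one trichloroacetate (NaHCO3, toluene/Et2O), the quinolinonyl group passing to the enamine from a trivalent copper intermediate. It comes back to the route at 4.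

Step 4: the chelated acyl-quinolinone may be too weak a heterodiene, and ring-B opening frees a 4-OH that can add irreversibly to the isobutenyl group. The fallback sets out from 8: NaBH4/CeCl3·7H2O in MeOH at −40 °C reduces the aryl ketone to the carbinol (4R)-2-[2-hydroxy-2-(4-hydroxy-1-methyl-2-oxo-1,2-dihydroquinolin-3-yl)ethyl]-2,6-dimethyl-4-(2-methylprop-1-en-1-yl)-3,4-dihydro-2H-pyrano[3,2-c]quinolin-5(6H)-one F2. CF3CO2H dehydrates it to the alkylidene quinoline-2,4-dione F3 (not isolated), which closes by the well-known intramolecular hetero-Diels–Alder reaction of Tietze type to the saturated bis-pyran F4, a mixture at the two ring-A fusion CH centres. DDQ in dioxane at 80 °C dehydrogenates ring A and the fallback comes back at 10, so the fusion stereochemistry is still set in step 5.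

Step 5: the shielded tetrasubstituted alkene may resist Pd/C. The fallback sets out from 10 and uses ionic hydrogenation (Et3SiH, CF3CO2H, CH2Cl2, 0 °C): protonation at the CMe2-bearing carbon gives the oxygen-stabilised benzylic cation, and hydride is again delivered from the open exo face. It comes back at 11 and makes no new compound (F0).

**Further compounds**
F1 | step 1 | (4-hydroxy-1-methyl-2-oxo-1,2-dihydroquinolin-3-yl)(2,4,6-trimethylphenyl)iodonium triflate | Cn1c(=O)c([I+]c2c(C)cc(C)cc2C)c(O)c2ccccc21.[O-]S(=O)(=O)C(F)(F)F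
F2 | step 4 | (4R)-2-[2-hydroxy-2-(4-hydroxy-1-methyl-2-oxo-1,2-dihydroquinolin-3-yl)ethyl]-2,6-dimethyl-4-(2-methylprop-1-en-1-yl)-3,4-dihydro-2H-pyrano[3,2-c]quinolin-5(6H)-one | OC(CC1(C)C[C@H](C=C(C)C)c2c(O1)c1ccccc1n(C)c2=O)c1c(O)c2ccccc2n(C)c1=O
F3 | step 4 | (4R)-2-[2-(1-methyl-2,4-dioxo-1,4-dihydroquinolin-3(2H)-ylidene)ethyl]-2,6-dimethyl-4-(2-methylprop-1-en-1-yl)-3,4-dihydro-2H-pyrano[3,2-c]quinolin-5(6H)-one | C(CC1(C)C[C@H](C=C(C)C)c2c(O1)c1ccccc1n(C)c2=O)=C1C(=O)c2ccccc2N(C)C1=O
F4 | step 4 | saturated bridged bis-pyran with the constitution of 11, mixture at the two ring-A fusion CH centres | Cn1c(=O)c2c(c3ccccc31)OC(C)(C)C1C2C[C@]2(C)C[C@H]1c1c(c3ccccc3n(C)c1=O)O2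
F0 | step 5 | none | none
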